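**Retrosynthetic overview**

1. Rings E, D, C and B are 1,2,3,5-tetraoxygenated arenes. Each diaryl ether bond is cut at the oxygen-flanked carbon (C4 of rings D, C, B) to a phenol plus 4-bromo-3,5-dimethoxybenzaldehyde, whose formyl group then becomes the next phenol.
2. The strategy rests on ring A: C1 carries the ether oxygen to ring B, C2, C4 and C6 carry hydroxyls, C3 and C5 are CH. This is a phloroglucinol whose alternating oxygens are the carbonyls of a folded triketide chain.
3. Ring A is therefore not coupled as an arene. It is cut at C3–C4 (Claisen retron) to a dimethyl 3,5-dioxoheptanedioate carrying the B–E aryloxy group on C4; the methoxycarbonyl group left on C3 is removed afterwards.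
4. The chain comes from γ-acylation of the bis-silyl enol ether of methyl 4-(aryloxy)acetoacetate with methyl malonyl chloride. This replaces a twofold homologation of an aryloxymalonyl dichloride, which is prone to ketene and pyranone formation.
5. Ring order: E and D are joined first, then C, then B (all bought as arenes); ring A is the only ring built, and it is built last. Decarboxylation and ninefold O-demethylation finish the route.

Key step: step 11

Abbreviation: Ar = 3,5-dimethoxy-4-{3,5-dimethoxy-4-[3,5-dimethoxy-4-(3,4,5-trimethoxyphenoxy)phenoxy]phenoxy}phenyl (rings B to E with nine methyl ethers, bonded through C1 of ring B).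

Assumption: the enol ether double bonds of 14, 15 and 17 are drawn Z. Their geometry has no consequence, because these carbons return to carbonyl or sp3 centres in step 10. Compound 17 is racemic at its aryloxy-bearing carbon, which ends as an aromatic carbon; the target has no stereocentre.

**Route**

Step 1
Reactants: 1 3,4,5-trimethoxyphenol; 2 4-bromo-3,5-dimethoxybenzaldehyde
Product: 3 3,5-dimethoxy-4-(3,4,5-trimethoxyphenoxy)benzaldehyde (rings D–E)
Conditions: CuI (10 mol %), picolinic acid (20 mol %), K3PO4, DMSO, 90 °C, argon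
Reagents that add atoms: none
Why: Ullmann-type copper-catalysed diaryl ether synthesis, in which the para-formyl group activates the C–Br bond between the two methoxy groups and the phenol has free ortho positions.

Step 2
Reactants: 3 3,5-dimethoxy-4-(3,4,5-trimethoxyphenoxy)benzaldehyde
Product: 5 3,5-dimethoxy-4-(3,4,5-trimethoxyphenoxy)phenol, via dimer aryl formate 4 (not isolated)
Conditions: mCPBA, CH2Cl2, 0 °C to rt; then K2CO3 (cat.), MeOH, rt
Reagents that add atoms: mCPBA (3-chloroperoxybenzoic acid), O=C(OO)c1cccc(Cl)c1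
Why: Baeyer–Villiger (Dakin-type) oxidation, in which the electron-rich aryl group with its para oxygen donor migrates in preference to hydrogen, followed by methanolysis of the formate.

Step 3
Reactants: 5 3,5-dimethoxy-4-(3,4,5-trimethoxyphenoxy)phenol; 2 4-bromo-3,5-dimethoxybenzaldehyde
Product: 6 3,5-dimethoxy-4-[3,5-dimethoxy-4-(3,4,5-trimethoxyphenoxy)phenoxy]benzaldehyde (rings C–E)
Conditions: CuI (10 mol %), picolinic acid (20 mol %), K3PO4, DMSO, 90 °C, argon
Reagents that add atoms: none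
Why: The same Ullmann-type etherification as in step 1; the phenol oxygen of 5 sits in the same unhindered environment as that of 1.

Step 4
Reactants: 6 trimer aldehyde
Product: 8 3,5-dimethoxy-4-[3,5-dimethoxy-4-(3,4,5-trimethoxyphenoxy)phenoxy]phenol, via trimer aryl formate 7 (not isolated)
Conditions: mCPBA, CH2Cl2, 0 °C to rt; then K2CO3 (cat.), MeOH, rt
Reagents that add atoms: mCPBA (3-chloroperoxybenzoic acid), O=C(OO)c1cccc(Cl)c1
Why: Baeyer–Villiger oxidation with aryl migration as in step 2, then formate methanolysis.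

Step 5
Reactants: 8 trimer phenol; 2 4-bromo-3,5-dimethoxybenzaldehyde
Product: 9 3,5-dimethoxy-4-{3,5-dimethoxy-4-[3,5-dimethoxy-4-(3,4,5-trimethoxyphenoxy)phenoxy]phenoxy}benzaldehyde (ArCHO, rings B–E)
Conditions: CuI (10 mol %), picolinic acid (20 mol %), K3PO4, DMSO, 90 °C, argon
Reagents that add atoms: none
Why: Third Ullmann-type etherification of the same activated bromide with a phenol of unchanged local structure.

Step 6
Reactants: 9 tetramer aldehyde ArCHO
Product: 11 tetramer phenol ArOH, via tetramer aryl formate 10 (not isolated)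
Conditions: mCPBA, CH2Cl2, 0 °C to rt; then K2CO3 (cat.), MeOH, rt
Reagents that add atoms: mCPBA (3-chloroperoxybenzoic acid), O=C(OO)c1cccc(Cl)c1
Why: Baeyer–Villiger oxidation with aryl migration as in step 2, then formate methanolysis, giving the free hydroxyl on C1 of ring B.

Step 7
Reactants: 11 tetramer phenol ArOH; 12 methyl 4-chloro-3-oxobutanoate
Product: 13 methyl 4-(ArO)-3-oxobutanoate
Conditions: NaH (2.2 equiv), THF/DMF, 0 °C to rt; then 1 M HCl
Reagents that add atoms: none
Why: Williamson O-alkylation, in which the second equivalent of NaH holds 12 as its sodium enolate and so protects the ketone while the aryloxide displaces the primary chloride by SN2, a known way to 4-aryloxyacetoacetates.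

Step 8
Reactants: 13 methyl 4-(ArO)-3-oxobutanoate
Product: 14 methyl (Z)-4-(ArO)-3-(trimethylsilyloxy)but-2-enoate
Conditions: TMSCl, Et3N, toluene, rt; filtered and concentrated under argon
Reagents that add atoms: TMSCl (chlorotrimethylsilane), C[Si](C)(C)Cl
Why: Silyl enol ether formation by O-silylation of the β-keto ester enol on its C2 side, the standard first stage towards a 1,3-bis-silyl enol ether.

Step 9
Reactants: 14 methyl (Z)-4-(ArO)-3-(trimethylsilyloxy)but-2-enoate
Product: 15 (1Z,3Z)-4-(ArO)-1-methoxy-1,3-bis(trimethylsilyloxy)buta-1,3-diene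
Conditions: LDA, THF, −78 °C; then TMSCl, −78 °C to rt; used crude
Reagents that add atoms: TMSCl (chlorotrimethylsilane), C[Si](C)(C)Cl
Why: Vinylogous (γ) deprotonation of the β-silyloxy enoate gives a lithium dienolate that TMSCl traps on the ester oxygen, the usual preparation of 1,3-bis-silyl enol ethers as masked acetoacetate dianions, of which 4-aryloxy members are known.

Step 10
Reactants: 15 (1Z,3Z)-4-(ArO)-1-methoxy-1,3-bis(trimethylsilyloxy)buta-1,3-diene; 16 methyl 3-chloro-3-oxopropanoate (methyl malonyl chloride)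
Product: 18 dimethyl 4-(ArO)-3,5-dioxoheptanedioate, via silyl enol ether 17 (not isolated)
Conditions: CH2Cl2, −78 °C to rt; then cold 1 M HCl
Reagents that add atoms: none
Why: Uncatalysed Mukaiyama-type C-acylation, in which the 1,3-bis-silyl enol ether attacks the acid chloride through its terminal carbon (C4, bearing OAr), TMSCl is lost to leave 17 and acidic work-up unmasks the tetracarbonyl chain, a known route to 3,5-dioxopimelates with no base present to enolise the malonyl chloride.

Step 11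
Reactants: 18 dimethyl 4-(ArO)-3,5-dioxoheptanedioate
Product: 19 methyl 3-(ArO)-2,4,6-trihydroxybenzoate
Conditions: NaOMe (4 equiv), MeOH (0.02 M), 0 °C to 65 °C, argon; then 1 M HCl, 0 °C
Reagents that add atoms: none
Why: Methoxide removes first the C4 proton and then a C2 proton; the C2 carbanion of the β-keto ester adds to the C7 ester carbonyl of the other arm and methoxide leaves, an intramolecular Claisen (Dieckmann-type) condensation of the kind that turns 3,5-dioxo diesters into phloroglucinol carboxylates. Ring A closes by a 6-(enolendo)-exo-trig acyl substitution that joins future C3 (CH) to future C4 (the C–OH para to the ether carbon), and the cyclohexane-1,3,5-trione formed tautomerises at once to the arene, whose phenoxide is the thermodynamic sink. No stereocentre is formed, and because the two malonyl arms are identical it does not matter which one acts as the nucleophile. The selectivity needed is C-acylation over O-acylation: the C5 enol oxygen can attack the C1 ester to give a 4-hydroxy-2-pyranone, but methanolic methoxide reopens that lactone whereas aromatisation of the carbocycle is not reversible, so the material should drain to 19. Retro-Claisen cleavage is held back because the 1,3-diketone is present as its enolate, and dilution suppresses intermolecular condensation.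

Step 12
Reactants: 19 methyl 3-(ArO)-2,4,6-trihydroxybenzoate
Product: 21 2-(ArO)benzene-1,3,5-triol, via trihydroxybenzoic acid 20 (not isolated)
Conditions: KOH, MeOH/H2O (degassed), 80 °C, argon; then 2 M HCl to pH 2, 60 °C
Reagents that add atoms: none
Why: Ester saponification followed by protodecarboxylation, since a 2,4,6-trihydroxybenzoic acid loses CO2 on gentle warming in acid through its C1-protonated keto tautomer (a vinylogous β-keto acid), as phloroglucinolcarboxylic acid itself does.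

Step 13
Reactants: 21 2-(ArO)benzene-1,3,5-triol
Product: 22 2-{4-[4-[4-(3,4,5-trihydroxyphenoxy)-3,5-dihydroxyphenoxy]-3,5-dihydroxyphenoxy]-3,5-dihydroxyphenoxy}benzene-1,3,5-triol (target)
Conditions: BBr3 (20 equiv), CH2Cl2, −78 °C to rt, argon; then H2O, 0 °C
Reagents that add atoms: none
Why: BBr3 ether cleavage, in which each methoxy oxygen coordinates boron and bromide removes the methyl group by SN2, whereas the diaryl ether links offer no sp3 carbon and should survive; water then hydrolyses the aryl borates.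

**Compound list**

1 | 3,4,5-trimethoxyphenol | COc1cc(O)cc(OC)c1OC | starting material
2 | 4-bromo-3,5-dimethoxybenzaldehyde | COc1cc(C=O)cc(OC)c1Br | starting material
3 | 3,5-dimethoxy-4-(3,4,5-trimethoxyphenoxy)benzaldehyde | O=Cc1cc(OC)c(Oc2cc(OC)c(OC)c(OC)c2)c(OC)c1 | intermediate
4 | 3,5-dimethoxy-4-(3,4,5-trimethoxyphenoxy)phenyl formate | O=COc1cc(OC)c(Oc2cc(OC)c(OC)c(OC)c2)c(OC)c1 | intermediate (not isolated)
5 | 3,5-dimethoxy-4-(3,4,5-trimethoxyphenoxy)phenol | Oc1cc(OC)c(Oc2cc(OC)c(OC)c(OC)c2)c(OC)c1 | intermediate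
6 | 3,5-dimethoxy-4-[3,5-dimethoxy-4-(3,4,5-trimethoxyphenoxy)phenoxy]benzaldehyde | O=Cc1cc(OC)c(Oc2cc(OC)c(Oc3cc(OC)c(OC)c(OC)c3)c(OC)c2)c(OC)c1 | intermediate
7 | 3,5-dimethoxy-4-[3,5-dimethoxy-4-(3,4,5-trimethoxyphenoxy)phenoxy]phenyl formate | O=COc1cc(OC)c(Oc2cc(OC)c(Oc3cc(OC)c(OC)c(OC)c3)c(OC)c2)c(OC)c1 | intermediate (not isolated)
8 | 3,5-dimethoxy-4-[3,5-dimethoxy-4-(3,4,5-trimethoxyphenoxy)phenoxy]phenol | Oc1cc(OC)c(Oc2cc(OC)c(Oc3cc(OC)c(OC)c(OC)c3)c(OC)c2)c(OC)c1 | intermediate
9 | 3,5-dimethoxy-4-{3,5-dimethoxy-4-[3,5-dimethoxy-4-(3,4,5-trimethoxyphenoxy)phenoxy]phenoxy}benzaldehyde (ArCHO) | O=Cc1cc(OC)c(Oc2cc(OC)c(Oc3cc(OC)c(Oc4cc(OC)c(OC)c(OC)c4)c(OC)c3)c(OC)c2)c(OC)c1 | intermediate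
10 | 3,5-dimethoxy-4-{3,5-dimethoxy-4-[3,5-dimethoxy-4-(3,4,5-trimethoxyphenoxy)phenoxy]phenoxy}phenyl formate | O=COc1cc(OC)c(Oc2cc(OC)c(Oc3cc(OC)c(Oc4cc(OC)c(OC)c(OC)c4)c(OC)c3)c(OC)c2)c(OC)c1 | intermediate (not isolated)
11 | 3,5-dimethoxy-4-{3,5-dimethoxy-4-[3,5-dimethoxy-4-(3,4,5-trimethoxyphenoxy)phenoxy]phenoxy}phenol (ArOH) | Oc1cc(OC)c(Oc2cc(OC)c(Oc3cc(OC)c(Oc4cc(OC)c(OC)c(OC)c4)c(OC)c3)c(OC)c2)c(OC)c1 | intermediate
12 | methyl 4-chloro-3-oxobutanoate | COC(=O)CC(=O)CCl | starting material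
13 | methyl 4-(ArO)-3-oxobutanoate | COC(=O)CC(=O)COc1cc(OC)c(Oc2cc(OC)c(Oc3cc(OC)c(Oc4cc(OC)c(OC)c(OC)c4)c(OC)c3)c(OC)c2)c(OC)c1 | intermediate
14 | methyl (Z)-4-(ArO)-3-(trimethylsilyloxy)but-2-enoate | COC(=O)/C=C(\O[Si](C)(C)C)COc1cc(OC)c(Oc2cc(OC)c(Oc3cc(OC)c(Oc4cc(OC)c(OC)c(OC)c4)c(OC)c3)c(OC)c2)c(OC)c1 | intermediate
15 | (1Z,3Z)-4-(ArO)-1-methoxy-1,3-bis(trimethylsilyloxy)buta-1,3-diene | C[Si](C)(C)O/C(OC)=C\C(O[Si](C)(C)C)=C\Oc1cc(OC)c(Oc2cc(OC)c(Oc3cc(OC)c(Oc4cc(OC)c(OC)c(OC)c4)c(OC)c3)c(OC)c2)c(OC)c1 | intermediate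
16 | methyl 3-chloro-3-oxopropanoate (methyl malonyl chloride) | COC(=O)CC(=O)Cl | starting material
17 | dimethyl (Z)-4-(ArO)-5-oxo-3-(trimethylsilyloxy)hept-2-enedioate (racemic) | COC(=O)/C=C(\O[Si](C)(C)C)C(Oc1cc(OC)c(Oc2cc(OC)c(Oc3cc(OC)c(Oc4cc(OC)c(OC)c(OC)c4)c(OC)c3)c(OC)c2)c(OC)c1)C(=O)CC(=O)OC | intermediate (not isolated)
18 | dimethyl 4-(ArO)-3,5-dioxoheptanedioate | COC(=O)CC(=O)C(Oc1cc(OC)c(Oc2cc(OC)c(Oc3cc(OC)c(Oc4cc(OC)c(OC)c(OC)c4)c(OC)c3)c(OC)c2)c(OC)c1)C(=O)CC(=O)OC | intermediate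
19 | methyl 3-(ArO)-2,4,6-trihydroxybenzoate | COC(=O)c1c(O)cc(O)c(Oc2cc(OC)c(Oc3cc(OC)c(Oc4cc(OC)c(Oc5cc(OC)c(OC)c(OC)c5)c(OC)c4)c(OC)c3)c(OC)c2)c1O | intermediate
20 | 3-(ArO)-2,4,6-trihydroxybenzoic acid | OC(=O)c1c(O)cc(O)c(Oc2cc(OC)c(Oc3cc(OC)c(Oc4cc(OC)c(Oc5cc(OC)c(OC)c(OC)c5)c(OC)c4)c(OC)c3)c(OC)c2)c1O | intermediate (not isolated)
21 | 2-(ArO)benzene-1,3,5-triol | Oc1cc(O)c(Oc2cc(OC)c(Oc3cc(OC)c(Oc4cc(OC)c(Oc5cc(OC)c(OC)c(OC)c5)c(OC)c4)c(OC)c3)c(OC)c2)c(O)c1 | intermediate
22 | 2-{4-[4-[4-(3,4,5-trihydroxyphenoxy)-3,5-dihydroxyphenoxy]-3,5-dihydroxyphenoxy]-3,5-dihydroxyphenoxy}benzene-1,3,5-triol | Oc1cc(O)c(Oc2cc(O)c(Oc3cc(O)c(Oc4cc(O)c(Oc5cc(O)c(O)c(O)c5)c(O)c4)c(O)c3)c(O)c2)c(O)c1 | target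

**Step count**

Total step count: 13.
Longest linear sequence: 13 steps (1 to 22).

**Steps most likely to fail**

1. Step 11. The chain may close through oxygen (lactonisation to the pyranone) faster than the lactone is reopened, or may fragment by retro-Claisen attack of methoxide before ring closure. The fallback sets out from phenol 11 and gives up the folding of ring A. A fourth copper-catalysed etherification with bromoaldehyde 2 (CuI, picolinic acid, K3PO4, DMSO, 90 °C) should give the pentamer aldehyde F1. Baeyer–Villiger oxidation (mCPBA, CH2Cl2) should give the pentamer aryl formate F2, and methanolysis (K2CO3, MeOH) the pentamer phenol F3, in which ring A already carries its three oxygens as one hydroxyl and two methyl ethers. BBr3 in CH2Cl2 (−78 °C to rt) then removes all eleven methyl groups, and the fallback comes back to the route at target 22.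

2. Step 10. The acid chloride may be consumed by O-acylation or by desilylation of the diene through adventitious HCl, or the tetracarbonyl product may cyclise during the acidic work-up. The fallback sets out from phenol 11 and builds both arms from a malonate. Alkylation with diethyl bromomalonate (K2CO3, acetone, reflux) should give diethyl 2-(ArO)malonate F4. Saponification (LiOH, THF/H2O, 0 °C) gives 2-(ArO)malonic acid F5, and (COCl)2 with catalytic DMF in CH2Cl2 gives 2-(ArO)malonyl dichloride F6. Twofold C-acylation of Meldrum's acid (pyridine, CH2Cl2, 0 °C) gives the bis(acyl Meldrum's acid) F7, and boiling methanol opens both dioxanediones with loss of acetone and CO2. The fallback comes back to the route at compound 18.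

3. Step 5 (the same coupling serves steps 1 and 3, but here the phenol is the most valuable). Activation of the C–Br bond between two methoxy groups may be slow, so that hydrodebromination and base-induced degradation of the aldehyde outrun C–O bond formation. The fallback sets out from phenol 8 and reverses the roles of the partners. Tf2O and pyridine in CH2Cl2 should give the trimer aryl triflate F8. Miyaura borylation (B2pin2, Pd(dppf)Cl2, KOAc, dioxane, 90 °C) gives the trimer aryl pinacol boronate F9. Chan–Lam coupling of F9 with 4-hydroxy-3,5-dimethoxybenzaldehyde (Cu(OAc)2, pyridine, 4 Å molecular sieves, air, MeCN, rt to 50 °C) puts the hindered partner in the role of the phenol. The fallback comes back to the route at aldehyde 9.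

**Further compounds**

F1 | step 11 | 3,5-dimethoxy-4-(ArO)benzaldehyde (pentamer aldehyde) | O=Cc1cc(OC)c(Oc2cc(OC)c(Oc3cc(OC)c(Oc4cc(OC)c(Oc5cc(OC)c(OC)c(OC)c5)c(OC)c4)c(OC)c3)c(OC)c2)c(OC)c1
F2 | step 11 | 3,5-dimethoxy-4-(ArO)phenyl formate (pentamer aryl formate) | O=COc1cc(OC)c(Oc2cc(OC)c(Oc3cc(OC)c(Oc4cc(OC)c(Oc5cc(OC)c(OC)c(OC)c5)c(OC)c4)c(OC)c3)c(OC)c2)c(OC)c1
F3 | step 11 | 3,5-dimethoxy-4-(ArO)phenol (pentamer phenol) | Oc1cc(OC)c(Oc2cc(OC)c(Oc3cc(OC)c(Oc4cc(OC)c(Oc5cc(OC)c(OC)c(OC)c5)c(OC)c4)c(OC)c3)c(OC)c2)c(OC)c1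
F4 | step 10 | diethyl 2-(ArO)malonate | CCOC(=O)C(Oc1cc(OC)c(Oc2cc(OC)c(Oc3cc(OC)c(Oc4cc(OC)c(OC)c(OC)c4)c(OC)c3)c(OC)c2)c(OC)c1)C(=O)OCC
F5 | step 10 | 2-(ArO)malonic acid | OC(=O)C(Oc1cc(OC)c(Oc2cc(OC)c(Oc3cc(OC)c(Oc4cc(OC)c(OC)c(OC)c4)c(OC)c3)c(OC)c2)c(OC)c1)C(=O)O
F6 | step 10 | 2-(ArO)malonyl dichloride | ClC(=O)C(Oc1cc(OC)c(Oc2cc(OC)c(Oc3cc(OC)c(Oc4cc(OC)c(OC)c(OC)c4)c(OC)c3)c(OC)c2)c(OC)c1)C(=O)Cl
F7 | step 10 | 5,5'-[2-(ArO)-1,3-dihydroxypropane-1,3-diylidene]bis(2,2-dimethyl-1,3-dioxane-4,6-dione) | CC5(C)OC(=O)C(=C(O)C(Oc1cc(OC)c(Oc2cc(OC)c(Oc3cc(OC)c(Oc4cc(OC)c(OC)c(OC)c4)c(OC)c3)c(OC)c2)c(OC)c1)C(O)=C6C(=O)OC(C)(C)OC6=O)C(=O)O5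
F8 | step 5 | 3,5-dimethoxy-4-[3,5-dimethoxy-4-(3,4,5-trimethoxyphenoxy)phenoxy]phenyl trifluoromethanesulfonate | O=S(=O)(Oc1cc(OC)c(Oc2cc(OC)c(Oc3cc(OC)c(OC)c(OC)c3)c(OC)c2)c(OC)c1)C(F)(F)F
F9 | step 5 | 2-{3,5-dimethoxy-4-[3,5-dimethoxy-4-(3,4,5-trimethoxyphenoxy)phenoxy]phenyl}-4,4,5,5-tetramethyl-1,3,2-dioxaborolane | CC1(C)OB(OC1(C)C)c1cc(OC)c(Oc2cc(OC)c(Oc3cc(OC)c(OC)c(OC)c3)c(OC)c2)c(OC)c1
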